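**Retrosynthetic overview**
1. The plan rests on ring F. It is a phenyl ring with oxygen on C3, C4 and C5 and CH at C2 and C6, and its C1 is bound to the ring E C4 oxygen, which is wedged between the ring E C3 and C5 oxygens. An ynol ether (F C1, C6) and a dioxygenated vinylketene (F C2–C5) deliver exactly this pattern on benzannulation.
2. Target ⇒ (ether cleavage, debenzylation) protected hexamer ⇒ (bonds F C1–C2, F C5–C6, F C4–C5) ring E C4 ethynyl ether of the A–B–C–D–E pentamer + (Z)-4-benzyloxy-1-diazo-3-methoxybut-3-en-2-one.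
3. Ethynyl ether ⇒ pentamer phenol + trichloroethylene. Diazo ketone ⇒ methyl methoxyacetate + methyl formate + benzyl bromide.
4. Pentamer phenol ⇒ 2,4,6-trimethoxyphenol, grown by four cycles of copper-catalysed O-arylation with a bromobenzaldehyde (CHO para or ortho to Br) and Baeyer–Villiger conversion of CHO into the next phenol.
5. Rings A to E are bought as benzene rings and joined in the order A, B, C, D, E. Ring F is the only ring that is built, and it is built last.

Key step: step 17

Remark: C1 of rings B, C, E and F carries the ether oxygen that points towards ring A, and in ring D C1 carries the oxygen to ring C and C6 the oxygen to ring E; the target has no stereocentre, so only the alkene geometry of the four-carbon unit has to be stated.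

**Step 1**
Reactants: 1 2,4,6-trimethoxyphenol; 2 4-bromo-2,6-dimethoxybenzaldehyde
Product: 3 A–B aldehyde 2,6-dimethoxy-4-(2,4,6-trimethoxyphenoxy)benzaldehyde
Conditions: CuI (10 mol %), picolinic acid (20 mol %), K3PO4, DMSO, 90 °C, Ar
Reagents that add atoms: none
Why: An Ullmann-type C–O coupling should work because the C–Br carbon of 2 has hydrogen at both ortho positions and an activating para formyl group, while the CuI/picolinic acid system tolerates phenols with two ortho substituents.

**Step 2**
Reactants: 3 A–B aldehyde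
Product: 5 A–B phenol 2,6-dimethoxy-4-(2,4,6-trimethoxyphenoxy)phenol, via A–B formate 4 (not isolated)
Conditions: mCPBA, CH2Cl2, 0 °C to rt; aq. Na2S2O3/NaHCO3 wash; then Et3N (cat.), MeOH, rt, Ar
Reagents that add atoms: 3-chloroperbenzoic acid, OOC(=O)c1cccc(Cl)c1
Why: Baeyer–Villiger oxidation of a benzaldehyde with two ortho methoxy groups and a para aryloxy group proceeds by aryl migration, the formate 4 shields the easily oxidised phenol from the peracid, and amine-catalysed methanolysis then frees 5.

**Step 3**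
Reactants: 5 A–B phenol; 2 4-bromo-2,6-dimethoxybenzaldehyde
Product: 6 A–B–C aldehyde 4-[2,6-dimethoxy-4-(2,4,6-trimethoxyphenoxy)phenoxy]-2,6-dimethoxybenzaldehyde
Conditions: CuI (10 mol %), picolinic acid (20 mol %), K3PO4, DMSO, 90 °C, Ar
Reagents that add atoms: none
Why: This is the same Ullmann-type C–O coupling as in step 1, since 5 ends in the same 2,6-dimethoxyphenol unit as 1 and the diaryl ether already present is inert to copper and phosphate.

**Step 4**
Reactants: 6 A–B–C aldehyde
Product: 8 A–B–C phenol 4-[2,6-dimethoxy-4-(2,4,6-trimethoxyphenoxy)phenoxy]-2,6-dimethoxyphenol, via A–B–C formate 7 (not isolated)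
Conditions: mCPBA, CH2Cl2, 0 °C to rt; aq. Na2S2O3/NaHCO3 wash; then Et3N (cat.), MeOH, rt, Ar
Reagents that add atoms: 3-chloroperbenzoic acid, OOC(=O)c1cccc(Cl)c1
Why: Baeyer–Villiger oxidation with aryl migration followed by formate methanolysis should run as in step 2, because the formyl-bearing ring has the same substitution pattern.

**Step 5**
Reactants: 9 5-bromo-1,2,3-trimethoxybenzene
Product: 10 6-bromo-2,3,4-trimethoxybenzaldehyde
Conditions: Cl2CHOMe, TiCl4, CH2Cl2, −10 to 0 °C; then ice-water
Reagents that add atoms: dichloromethyl methyl ether, COC(Cl)Cl; water, O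
Why: In this Rieche formylation the two free ring positions of 9 are equivalent and each lies para to one methoxy group and ortho to another, so a single aldehyde with CHO next to Br should result.

**Step 6**
Reactants: 8 A–B–C phenol; 10 6-bromo-2,3,4-trimethoxybenzaldehyde
Product: 11 A–B–C–D aldehyde (2,3,4-trimethoxybenzaldehyde that carries at C6 the aryloxy group derived from 8)
Conditions: CuI (20 mol %), picolinic acid (40 mol %), K3PO4, DMSO, 105 °C, Ar
Reagents that add atoms: none
Why: In this Ullmann-type C–O coupling the ortho formyl group activates the C–Br bond and can hold copper close to it, which should offset the crowding of a diaryl ether with three ortho substituents.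

**Step 7**
Reactants: 11 A–B–C–D aldehyde
Product: 13 A–B–C–D phenol (2,3,4-trimethoxyphenol that carries at C6 the aryloxy group derived from 8; free OH on ring D C6), via A–B–C–D formate 12 (not isolated)
Conditions: mCPBA, CH2Cl2, 0 °C to rt; aq. Na2S2O3/NaHCO3 wash; then Et3N (cat.), MeOH, rt, Ar
Reagents that add atoms: 3-chloroperbenzoic acid, OOC(=O)c1cccc(Cl)c1
Why: Baeyer–Villiger oxidation should again go by aryl migration, since the formyl carbon has ortho methoxy, ortho aryloxy and para methoxy donors, and methanolysis of 12 then places the ring D C6 oxygen.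

**Step 8**
Reactants: 13 A–B–C–D phenol; 2 4-bromo-2,6-dimethoxybenzaldehyde
Product: 14 A–B–C–D–E aldehyde (2,6-dimethoxybenzaldehyde that carries at C4 the aryloxy group derived from 13)
Conditions: CuI (20 mol %), picolinic acid (40 mol %), K3PO4, DMSO, 100 °C, Ar
Reagents that add atoms: none
Why: In this Ullmann-type C–O coupling the crowded partner is again the phenol and the bromide is unhindered and para-formyl activated, which is the pairing that already serves in steps 1 and 3.

**Step 9**
Reactants: 14 A–B–C–D–E aldehyde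
Product: 16 pentamer phenol (2,6-dimethoxyphenol that carries at C4 the aryloxy group derived from 13; free OH on ring E C4), via pentamer formate 15 (not isolated)
Conditions: mCPBA, CH2Cl2, 0 °C to rt; aq. Na2S2O3/NaHCO3 wash; then Et3N (cat.), MeOH, rt, Ar
Reagents that add atoms: 3-chloroperbenzoic acid, OOC(=O)c1cccc(Cl)c1
Why: Baeyer–Villiger oxidation with aryl migration and formate methanolysis should run as in steps 2 and 4, on the same 4-aryloxy-2,6-dimethoxybenzaldehyde pattern.

**Step 10**
Reactants: 16 pentamer phenol; 17 trichloroethylene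
Product: 18 pentamer (E)-1,2-dichlorovinyl ether at ring E C4
Conditions: K2CO3, DMF, 70 °C, Ar
Reagents that add atoms: none
Why: Base takes HCl from trichloroethylene and the phenoxide adds anti to the slim, linear dichloroacetylene so formed (net vinylic substitution, the standard entry to aryl 1,2-dichlorovinyl ethers), so the crowding at the ring E C4 oxygen should hardly matter.

**Step 11**
Reactants: 18 pentamer dichlorovinyl ether
Product: 21 pentamer ethynyl ether at ring E C4, via chloroethynyl ether 19 (not isolated), via lithium acetylide 20 (not isolated)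
Conditions: n-BuLi (2.5 equiv), THF, −78 to −40 °C; then H2O, −78 °C; neutral work-up, Et3N-deactivated silica
Reagents that add atoms: n-butyllithium, [Li]CCCC (lithium of 20 only)
Why: This is the known conversion of 1,2-dichlorovinyl ethers into ynol ethers, in which n-BuLi removes HCl to give 19, Cl/Li exchange gives 20, water protonates it, and the same quench undoes any stray ring lithiation.

**Step 12**
Reactants: 22 methyl methoxyacetate; 23 methyl formate; 24 benzyl bromide
Product: 26 methyl (Z)-3-(benzyloxy)-2-methoxyprop-2-enoate, via sodium enolate 25 (not isolated)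
Conditions: NaH, 23 (excess), THF, 0 °C to rt; then 24, DMF, rt
Reagents that add atoms: sodium hydride, [Na+].[H-] (sodium of 25 only)
Why: A crossed Claisen condensation with the non-enolisable formate is followed by O-alkylation of the ambident enolate in a dipolar aprotic medium, as in β-alkoxyacrylate synthesis; C-benzylation would have to build a fully substituted carbon, and the alkene should settle with benzyloxy anti to the ester (Z).

**Step 13**
Reactants: 26 methyl (Z)-3-(benzyloxy)-2-methoxyprop-2-enoate
Product: 27 (Z)-3-(benzyloxy)-2-methoxyprop-2-enoic acid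
Conditions: LiOH, THF/H2O, rt; then aq. HCl to pH 3, 0 °C
Reagents that add atoms: lithium hydroxide, [Li+].[OH-]
Why: This is a saponification, and the β-alkoxyacrylate is a vinylogous carbonate whose enol ether should survive hydroxide and a brief cold acidification.

**Step 14**
Reactants: 27 (Z)-3-(benzyloxy)-2-methoxyprop-2-enoic acid
Product: 29 (Z)-3-(benzyloxy)-N,2-dimethoxy-N-methylprop-2-enamide, via acyl imidazole 28 (not isolated)
Conditions: CDI, CH2Cl2, rt; then MeNH(OMe)·HCl, rt
Reagents that add atoms: 1,1'-carbonyldiimidazole, O=C(n1ccnc1)n1ccnc1 (imidazolyl group of 28 only); N,O-dimethylhydroxylamine hydrochloride, CNOC.Cl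
Why: Amide coupling through the acyl imidazole keeps acid chlorides and strong acid away from the enol ether.

**Step 15**
Reactants: 29 Weinreb amide
Product: 30 (Z)-4-(benzyloxy)-3-methoxybut-3-en-2-one
Conditions: MeMgBr, THF, −20 to 0 °C; then aq. NH4Cl
Reagents that add atoms: methylmagnesium bromide, C[Mg]Br
Why: In this Weinreb ketone synthesis the N-methoxy-N-methyl amide takes up only one equivalent of the Grignard reagent, and donation from the two alkoxy groups makes the β-carbon a poor site for conjugate addition.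

**Step 16**
Reactants: 30 (Z)-4-(benzyloxy)-3-methoxybut-3-en-2-one
Product: 32 (Z)-4-(benzyloxy)-1-diazo-3-methoxybut-3-en-2-one, via trifluoroacetyl diketone 31 (not isolated)
Conditions: LiHMDS, THF, −78 °C; CF3CO2CH2CF3, −78 °C; cold dilute aq. HCl wash; then MsN3, Et3N, H2O (1 equiv), MeCN, rt, dark
Reagents that add atoms: 2,2,2-trifluoroethyl trifluoroacetate, O=C(OCC(F)(F)F)C(F)(F)F (CF3CO group of 31 only); methanesulfonyl azide, CS(=O)(=O)N=[N+]=[N-]
Why: Detrifluoroacetylative diazo transfer (Regitz type) is the standard route to α'-diazo enones: only the methyl group of 30 can be enolised, trifluoroacetylation activates it, and the sulfonyl azide delivers N2 with loss of the trifluoroacetyl group, without the pyrazoline formation that acylation of diazomethane by enoyl derivatives risks.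

**Step 17**
Reactants: 21 pentamer ethynyl ether; 32 (Z)-4-(benzyloxy)-1-diazo-3-methoxybut-3-en-2-one
Product: 36 protected hexamer (ring F with OMe on C3 and OBn on C4 and free OH on C5), via vinylketene 33 (not isolated), via vinylcyclobutenone 34 (not isolated), via dienylketene 35 (not isolated)
Conditions: 32 (1.5 equiv, slow addition), ClCH2CH2Cl, hν (medium-pressure Hg lamp, Pyrex filter, >300 nm), 20 °C, Ar; then 80 °C
Reagents that add atoms: none
Why: Light above 300 nm, where the polyaryl ether 21 hardly absorbs, expels N2 from 32 and the alkenyl group shifts (Wolff rearrangement) to give vinylketene 33. The electron-rich terminal carbon of the ynol ether attacks the ketene carbonyl carbon, so the [2+2] adduct is 34 with the ring E oxygen on C3 and the dioxygenated vinyl group on C4, which forms ring F bonds C5–C6 and C1–C2. At 80 °C 34 opens by reversible 4π electrocyclic cleavage of its C1–C4 bond to dienylketene 35, and ring F closes by 6π electrocyclisation (bond F C4–C5) followed by enolisation to the phenol. The closest known reaction type is the photochemical Wolff variant of the Danheiser benzannulation, which is established for alkoxy- and silyloxyalkynes. No stereocentre remains, because the one sp3 carbon of 34 becomes the aromatic CH at F C2 and the geometry of the benzyloxy alkene is lost on aromatisation. Only regioselectivity is needed, and the polarisation of the O–C≡C–H unit secures it: the aryloxy carbon ends up meta to the new hydroxyl, between the two CH groups, with methoxy on F C3, benzyloxy on F C4 and OH on F C5.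

**Step 18**
Reactants: 36 protected hexamer
Product: 37 tridecamethyl ether of the target (ring F with OMe on C3 and free OH on C4 and C5)
Conditions: H2 (1 atm), 10% Pd/C, EtOAc/MeOH, rt
Reagents that add atoms: none
Why: Catalytic hydrogenolysis removes the single benzyl ether as toluene, which keeps a benzylating agent out of the Lewis acid step, where it could alkylate the electron-rich rings.

**Step 19**
Reactants: 37 tridecamethyl ether of the target
Product: 38 target CNP0175585.0
Conditions: BBr3 (excess), CH2Cl2, −78 °C to rt, Ar; then H2O, 0 °C; degassed solvents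
Reagents that add atoms: none
Why: In this Lewis acid ether cleavage BBr3 binds each methoxy oxygen and bromide attacks the methyl carbon by SN2, whereas the five diaryl ether links offer no sp3 carbon and should stay intact.

**Compound list**
1 | 2,4,6-trimethoxyphenol | COc1cc(OC)c(O)c(OC)c1 | starting material
2 | 4-bromo-2,6-dimethoxybenzaldehyde | O=Cc1c(OC)cc(Br)cc1OC | starting material
3 | A–B aldehyde, 2,6-dimethoxy-4-(2,4,6-trimethoxyphenoxy)benzaldehyde | O=Cc2c(OC)cc(Oc1c(OC)cc(OC)cc1OC)cc2OC | intermediate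
4 | A–B formate, 2,6-dimethoxy-4-(2,4,6-trimethoxyphenoxy)phenyl formate | O=COc2c(OC)cc(Oc1c(OC)cc(OC)cc1OC)cc2OC | intermediate
5 | A–B phenol, 2,6-dimethoxy-4-(2,4,6-trimethoxyphenoxy)phenol | Oc2c(OC)cc(Oc1c(OC)cc(OC)cc1OC)cc2OC | intermediate
6 | A–B–C aldehyde | O=Cc3c(OC)cc(Oc2c(OC)cc(Oc1c(OC)cc(OC)cc1OC)cc2OC)cc3OC | intermediate
7 | A–B–C formate | O=COc3c(OC)cc(Oc2c(OC)cc(Oc1c(OC)cc(OC)cc1OC)cc2OC)cc3OC | intermediate
8 | A–B–C phenol | Oc3c(OC)cc(Oc2c(OC)cc(Oc1c(OC)cc(OC)cc1OC)cc2OC)cc3OC | intermediate
9 | 5-bromo-1,2,3-trimethoxybenzene | COc1cc(Br)cc(OC)c1OC | starting material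
10 | 6-bromo-2,3,4-trimethoxybenzaldehyde | O=Cc1c(Br)cc(OC)c(OC)c1OC | intermediate
11 | A–B–C–D aldehyde | O=Cc4c(OC)c(OC)c(OC)cc4Oc3c(OC)cc(Oc2c(OC)cc(Oc1c(OC)cc(OC)cc1OC)cc2OC)cc3OC | intermediate
12 | A–B–C–D formate | O=COc4c(OC)c(OC)c(OC)cc4Oc3c(OC)cc(Oc2c(OC)cc(Oc1c(OC)cc(OC)cc1OC)cc2OC)cc3OC | intermediate
13 | A–B–C–D phenol | Oc4c(OC)c(OC)c(OC)cc4Oc3c(OC)cc(Oc2c(OC)cc(Oc1c(OC)cc(OC)cc1OC)cc2OC)cc3OC | intermediate
14 | A–B–C–D–E aldehyde | O=Cc5c(OC)cc(Oc4c(OC)c(OC)c(OC)cc4Oc3c(OC)cc(Oc2c(OC)cc(Oc1c(OC)cc(OC)cc1OC)cc2OC)cc3OC)cc5OC | intermediate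
15 | pentamer formate | O=COc5c(OC)cc(Oc4c(OC)c(OC)c(OC)cc4Oc3c(OC)cc(Oc2c(OC)cc(Oc1c(OC)cc(OC)cc1OC)cc2OC)cc3OC)cc5OC | intermediate
16 | pentamer phenol (free OH on ring E C4) | Oc5c(OC)cc(Oc4c(OC)c(OC)c(OC)cc4Oc3c(OC)cc(Oc2c(OC)cc(Oc1c(OC)cc(OC)cc1OC)cc2OC)cc3OC)cc5OC | intermediate
17 | trichloroethylene | ClC=C(Cl)Cl | starting material
18 | pentamer (E)-1,2-dichlorovinyl ether | Cl/C=C(/Cl)Oc5c(OC)cc(Oc4c(OC)c(OC)c(OC)cc4Oc3c(OC)cc(Oc2c(OC)cc(Oc1c(OC)cc(OC)cc1OC)cc2OC)cc3OC)cc5OC | intermediate
19 | pentamer chloroethynyl ether | ClC#COc5c(OC)cc(Oc4c(OC)c(OC)c(OC)cc4Oc3c(OC)cc(Oc2c(OC)cc(Oc1c(OC)cc(OC)cc1OC)cc2OC)cc3OC)cc5OC | intermediate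
20 | pentamer lithium aryloxyacetylide | [Li]C#COc5c(OC)cc(Oc4c(OC)c(OC)c(OC)cc4Oc3c(OC)cc(Oc2c(OC)cc(Oc1c(OC)cc(OC)cc1OC)cc2OC)cc3OC)cc5OC | intermediate
21 | pentamer ethynyl ether at ring E C4 | C#COc5c(OC)cc(Oc4c(OC)c(OC)c(OC)cc4Oc3c(OC)cc(Oc2c(OC)cc(Oc1c(OC)cc(OC)cc1OC)cc2OC)cc3OC)cc5OC | intermediate
22 | methyl methoxyacetate | COCC(=O)OC | starting material
23 | methyl formate | COC=O | starting material
24 | benzyl bromide | BrCc1ccccc1 | starting material
25 | sodium enolate of methyl 2-methoxy-3-oxopropanoate (configurationally labile) | [Na+].[O-]C=C(OC)C(=O)OC | intermediate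
26 | methyl (Z)-3-(benzyloxy)-2-methoxyprop-2-enoate | COC(=O)/C(OC)=C/OCc1ccccc1 | intermediate
27 | (Z)-3-(benzyloxy)-2-methoxyprop-2-enoic acid | OC(=O)/C(OC)=C/OCc1ccccc1 | intermediate
28 | (Z)-3-(benzyloxy)-1-(imidazol-1-yl)-2-methoxyprop-2-en-1-one | O=C(n1ccnc1)/C(OC)=C/OCc2ccccc2 | intermediate
29 | (Z)-3-(benzyloxy)-N,2-dimethoxy-N-methylprop-2-enamide | CON(C)C(=O)/C(OC)=C/OCc1ccccc1 | intermediate
30 | (Z)-4-(benzyloxy)-3-methoxybut-3-en-2-one | CC(=O)/C(OC)=C/OCc1ccccc1 | intermediate
31 | (Z)-6-(benzyloxy)-1,1,1-trifluoro-5-methoxyhex-5-ene-2,4-dione | O=C(CC(=O)C(F)(F)F)/C(OC)=C/OCc1ccccc1 | intermediate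
32 | (Z)-4-(benzyloxy)-1-diazo-3-methoxybut-3-en-2-one | [N-]=[N+]=CC(=O)/C(OC)=C/OCc1ccccc1 | intermediate
33 | (Z)-4-(benzyloxy)-3-methoxybuta-1,3-dien-1-one (vinylketene) | O=C=C/C(OC)=C/OCc1ccccc1 | intermediate
34 | 3-(pentamer-oxy)-4-[(Z)-2-(benzyloxy)-1-methoxyvinyl]cyclobut-2-en-1-one (racemic at C4) | O=C8C=C(Oc5c(OC)cc(Oc4c(OC)c(OC)c(OC)cc4Oc3c(OC)cc(Oc2c(OC)cc(Oc1c(OC)cc(OC)cc1OC)cc2OC)cc3OC)cc5OC)C8/C(OC)=C/OCc7ccccc7 | intermediate
35 | 6-(benzyloxy)-5-methoxy-3-(pentamer-oxy)hexa-1,3,5-trien-1-one, central double bond cis with respect to the carbon chain | O=C=C/C(Oc5c(OC)cc(Oc4c(OC)c(OC)c(OC)cc4Oc3c(OC)cc(Oc2c(OC)cc(Oc1c(OC)cc(OC)cc1OC)cc2OC)cc3OC)cc5OC)=C\C(OC)=C\OCc7ccccc7 | intermediate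
36 | protected hexamer, ring F 3-OMe, 4-OBn, 5-OH | Oc6cc(Oc5c(OC)cc(Oc4c(OC)c(OC)c(OC)cc4Oc3c(OC)cc(Oc2c(OC)cc(Oc1c(OC)cc(OC)cc1OC)cc2OC)cc3OC)cc5OC)cc(OC)c6OCc7ccccc7 | intermediate
37 | tridecamethyl ether of the target, ring F 3-OMe, 4-OH, 5-OH | Oc6cc(Oc5c(OC)cc(Oc4c(OC)c(OC)c(OC)cc4Oc3c(OC)cc(Oc2c(OC)cc(Oc1c(OC)cc(OC)cc1OC)cc2OC)cc3OC)cc5OC)cc(OC)c6O | intermediate
38 | CNP0175585.0 | Oc1cc(O)c(Oc2cc(O)c(Oc3cc(O)c(Oc4cc(O)c(O)c(O)c4Oc4cc(O)c(Oc5cc(O)c(O)c(O)c5)c(O)c4)c(O)c3)c(O)c2)c(O)c1 | target

**Total step count:** 19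
**Longest linear sequence:** 13 steps (steps 1–4, 6–11, 17–19)

**Steps most likely to fail**

1. **Step 17.**
 - Risk: The ketene may be used up before it adds to the aryl ynol ether, whose oxygen lone pair is partly shared with ring E. The competing processes are self-dimerisation, acylation of the freshly formed phenol, and carbene side paths. Residual light absorption by the oligomer may also slow the Wolff step.
 - Fallback: It sets out from 16 and returns to the route at 38. Phenol 16 is O-arylated with commercial 5-iodo-1,2,3-trimethoxybenzene (COc1cc(I)cc(OC)c1OC; CuI, picolinic acid, K3PO4, DMSO, 105 °C) to give the pentadecamethyl ether of the target F1. BBr3 in CH2Cl2, as in step 19, then cleaves F1 to 38. This gives up ring construction for an Ullmann-type capping of the crowded oxygen.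

2. **Step 6.**
 - Risk: Crowding by three ortho substituents around the new C–O bond may slow the copper cycle so much that loss of bromine from the aldehyde and oxidative decay of the phenoxide take over.
 - Fallback: It sets out from 9 and 8 and returns at 11. Br/Li exchange on 9 (n-BuLi, THF, −78 °C) and fluorination with N-fluorobenzenesulfonimide give 5-fluoro-1,2,3-trimethoxybenzene F2. Rieche formylation (Cl2CHOMe, TiCl4) gives 6-fluoro-2,3,4-trimethoxybenzaldehyde F3. Metal-free SNAr of 8 on F3 (Cs2CO3, DMSO, 120 °C) then gives 11, with the small fluoride as leaving group and the ortho formyl group stabilising the anionic adduct.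

3. **Step 19.**
 - Risk: Cleavage may stop short because partly cleaved boron aryloxides fall out of solution, and the free polyphenol may oxidise in air during aqueous isolation.
 - Fallback: It sets out from 37 and returns at 38. The crude product of the BBr3 treatment is not purified but acetylated at once (Ac2O, pyridine, rt) to the pentadecaacetate of the target F4. F4 is stable to air and silica, so under-cleaved material can be separated and resubmitted. Acid-catalysed methanolysis of F4 (HCl in MeOH, rt, Ar) and evaporation then give 38.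

**Further compounds**
F1 | step 17 | pentadecamethyl ether of the target | COc6cc(Oc5c(OC)cc(Oc4c(OC)c(OC)c(OC)cc4Oc3c(OC)cc(Oc2c(OC)cc(Oc1c(OC)cc(OC)cc1OC)cc2OC)cc3OC)cc5OC)cc(OC)c6OC
F2 | step 6 | 5-fluoro-1,2,3-trimethoxybenzene | COc1cc(F)cc(OC)c1OC
F3 | step 6 | 6-fluoro-2,3,4-trimethoxybenzaldehyde | O=Cc1c(F)cc(OC)c(OC)c1OC
F4 | step 19 | pentadecaacetate of the target | CC(=O)Oc1cc(OC(C)=O)c(Oc2cc(OC(C)=O)c(Oc3cc(OC(C)=O)c(Oc4cc(OC(C)=O)c(OC(C)=O)c(OC(C)=O)c4Oc4cc(OC(C)=O)c(Oc5cc(OC(C)=O)c(OC(C)=O)c(OC(C)=O)c5)c(OC(C)=O)c4)c(OC(C)=O)c3)c(OC(C)=O)c2)c(OC(C)=O)c1
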